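The vessel is stirred, kept at one temperature and fed its reagent in portions; watch the starting material, and note when its reading goes flat.

| setting | elm | maple | flask |
|---|---|---|---|
| starting material | 0.098 M | 0.15 M | 0.070 M |
| reagent | 0.084 M (in portions, 4) | 0.084 M (in portions, 4) | 0.0840 M (in portions, 4) |
| protic impurity | 1.4 mM | 1.4 mM | 1.40 mM |
| remark | run made earlier; portions every 15 s | run made earlier; portions every 15 s | the portions of reagent follow each other after 15 s, the first at the start |
| time |  |  | 10 h |

* the state of affairs at 10 h: stopped, and by what, or still going (it is still moving / the reagent has run out first / forward and back rates have come level / all of the starting material has reacted)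
* conversion of starting material at 10 h
* amount of target at 10 h, in percent of the starting material charged
* amount of side product A at 10 h, in percent of the starting material charged
* amount of target if the flask were left three thousand times as long, in percent of the starting material charged

- percentages count the starting material that a species holds: one side product B counts as two
- the analysis behind the earlier runs scatters by 0.5 percentage points, standard deviation
- on the list of suspects stand: starting material + protic impurity -> quenched substrate; starting material + intermediate A -> side product B; intermediate C <-> intermediate D; intermediate A -> intermediate C; target <-> isomer of the product; intermediate B -> side product A; reagent + intermediate B -> target; starting material + reagent -> intermediate B; starting material + reagent -> intermediate A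
- the reaction counts as stopped when no species that holds the starting material changes by six tenths of a point or more over the second half of the time

| run | time / h | starting material / % | target / % |
|---|---|---|---|
| elm | 0.667 | 30.5 | 4.8 |
| elm | 1.00 | 29.4 | 4.6 |
| elm | 2.00 | 28.9 | 5.0 |
| elm | 3.00 | 30.1 | 4.3 |
| elm | 5.00 | 29.9 | 4.4 |
| elm | 8.00 | 29.2 | 4.2 |
| maple | 0.667 | 52.8 | 2.8 |
| maple | 1.00 | 52.9 | 2.9 |
| maple | 2.00 | 53.7 | 2.7 |
| maple | 3.00 | 52.8 | 2.6 |
| maple | 5.00 | 52.7 | 2.8 |
| maple | 8.00 | 53.2 | 2.3 |

(scatter of a reading: 0.5 percentage points)

Read down the starting-material columns first. Elm goes from 30.5% at 0.667 h to 29.2% at 8.00 h and maple from 52.8% to 53.2%, with no steady fall in either, so in both runs the starting material had stopped falling by the first reading, as far as the scatter shows.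

Now read across, using the readings at 5.00 h. Elm consumed 68.7 mM of starting material and maple 71.0 mM, although maple held 1.53 times the [starting material] of elm. Both had the same [reagent] charge, which points to the reagent as the limiting reagent.

That gives the quantity to carry, the price, which reads 1.22 in elm: the reagent charged per starting material consumed. Maple reads 1.18.

My own reckoning for the flask uses elm's price, since elm's [starting material] lies nearer to the flask's than maple's does. The charge of 0.0840 M then pays for 68.7 mM of the 0.070 M present, which is 98.1% conversion, with the reagent giving out first. At maple's price it pays for 71.2 mM, more than the flask's starting material, so this is a close call.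

The forecast says the reagent has run out first, with conversion 97%, a little below my figure, target 6.8%, long-time target 6.8% and side product A 30%, of which it says “which is a guess”.

The simulated flask gives the reagent has run out first, conversion 97.7%, target 6.59%, side product A 38.4% and long-time target 6.59%.

    starting material + protic impurity → quenched substrate (k = 0.410 M⁻¹ s⁻¹)
    starting material + intermediate A → side product B (k = 0.00280 M⁻¹ s⁻¹)
    intermediate C ⇌ intermediate D (K = 0.230, k = 1.50 × 10⁻⁴ s⁻¹)
    intermediate A → intermediate C (k = 0.0170 s⁻¹)
    target ⇌ isomer of the product (K = 2.70, k = 0.00290 s⁻¹)
    intermediate B → side product A (k = 0.0170 s⁻¹)
    reagent + intermediate B → target (k = 0.360 M⁻¹ s⁻¹)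
    starting material + reagent → intermediate B (k = 0.0460 M⁻¹ s⁻¹)
    starting material + reagent → intermediate A (k = 0.0240 M⁻¹ s⁻¹)

The flask keeps 0.035% of its reagent at 10.0 h and has consumed 68.4 mM of starting material, a price of 1.23. The forecast parts from the flask on side product A, by 8.4 percentage points. That side product also holds the price down, as one part of the story: intermediate B that turns into it never takes a second reagent. The run without that step converts 76.8% against 97.7%.

Take a neighbour flask like this one but with 0.028 M of starting material: the price asks for 34.2 mM of reagent, so 59.3% of the charge should remain. Computed, it ends with 0% of its starting material and 56.4% of its reagent.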